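**Retrosynthetic overview**
1. The last bond formed is the CH2–CH2 bond C4′–C5′ of the hexadecyl chain (numbered from furan C5). It is cut into two carboxylic acids, tridecanoic acid and 5-[5-(2-methoxy-2-oxoethyl)furan-2-yl]pentanoic acid, which are joined as their N-hydroxyphthalimide esters by a nickel-electrocatalytic doubly decarboxylative coupling (two carbons of like, electrophilic polarity united through cathodically generated radicals).
2. Enabling feature: both carbons of this bond are unbranched primary CH2 groups, so each is the α-carbon of a primary carboxylic acid; C4′ is insulated from furan C5 by three methylenes. The electron-rich furan ring (O1, C2–C5) would not survive anodic Kolbe potentials, hence the reductive (cathodic) electrolysis.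
3. The furan acid comes from furfural: Wittig olefination with the (3-carboxypropyl)phosphonium ylide, alkene hydrogenation, then radical C–H methoxycarbonylmethylation at the only free α-position of the furan. This differentiates the two carboxyl groups without protecting groups.
4. Ring order: the furan ring is bought as furfural; no ring is formed in the route.

Key step: step 6

Remark on the chemistry: the target has no stereocentre and no stereogenic double bond, so it is achiral; the single-enantiomer requirement is met trivially and no step needs stereocontrol.

**Step 1**
Reactants: 1 furfural; 2 (3-carboxypropyl)triphenylphosphonium bromide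
Product: 4 (Z)-5-(furan-2-yl)pent-4-enoic acid, via sodium 4-(triphenylphosphoranylidene)butanoate 3 (not isolated)
Conditions: 2 (1.2 equiv), NaHMDS (2.4 equiv), THF, 0 °C; then 1, −78 °C → rt; aq. HCl work-up
Reagents that add atoms: NaHMDS, [Na+].C[Si](C)(C)[N-][Si](C)(C)C (supplies only the sodium of intermediate 3)
Why: Wittig olefination of a non-enolisable aromatic aldehyde with a non-stabilised carboxylate ylide should give the alkenoic acid directly (Z-major E/Z mixture expected; the geometry is irrelevant because the alkene is saturated in step 2).

**Step 2**
Reactants: 4 (Z)-5-(furan-2-yl)pent-4-enoic acid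
Product: 5 5-(furan-2-yl)pentanoic acid
Conditions: H2 (1 atm), 5% Pd/C, EtOAc, rt, stopped after 1 equiv H2
Reagents that add atoms: none
Why: Catalytic hydrogenation of the disubstituted, furan-conjugated alkene should be much faster than reduction of the aromatic furan at ambient pressure, so the chain is saturated selectively.

**Step 3**
Reactants: 5 5-(furan-2-yl)pentanoic acid; 6 methyl iodoacetate
Product: 7 5-[5-(2-methoxy-2-oxoethyl)furan-2-yl]pentanoic acid
Conditions: 6 (2 equiv), FeSO4·7H2O (cat.), 30% aq. H2O2 (slow addition), DMSO, rt
Reagents that add atoms: none
Why: Fenton-type homolytic aromatic substitution, in which HO• from Fe(II)/H2O2 cleaves DMSO to CH3•, CH3• abstracts iodine from 6, and the electrophilic •CH2CO2Me radical adds to the only free α-position of the electron-rich 2-alkylfuran before Fe(III) oxidation and proton loss rearomatise; the non-basic medium leaves the free carboxylic acid unalkylated.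

**Step 4**
Reactants: 7 5-[5-(2-methoxy-2-oxoethyl)furan-2-yl]pentanoic acid
Product: 8 1,3-dioxoisoindolin-2-yl 5-[5-(2-methoxy-2-oxoethyl)furan-2-yl]pentanoate
Conditions: N-hydroxyphthalimide (1.1 equiv), DIC (1.1 equiv), DMAP (cat.), CH2Cl2, rt
Reagents that add atoms: N-hydroxyphthalimide, O=C1c2ccccc2C(=O)N1O
Why: Steglich-type carbodiimide esterification activates only the free carboxylic acid and should leave the methyl ester and the furan untouched.

**Step 5**
Reactants: 9 tridecanoic acid
Product: 10 1,3-dioxoisoindolin-2-yl tridecanoate
Conditions: N-hydroxyphthalimide (1.1 equiv), DIC (1.1 equiv), DMAP (cat.), CH2Cl2, rt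
Reagents that add atoms: N-hydroxyphthalimide, O=C1c2ccccc2C(=O)N1O
Why: The same Steglich-type esterification on a simple fatty acid should give the crystalline redox-active ester.

**Step 6**
Reactants: 8 1,3-dioxoisoindolin-2-yl 5-[5-(2-methoxy-2-oxoethyl)furan-2-yl]pentanoate; 10 1,3-dioxoisoindolin-2-yl tridecanoate
Product: 11 methyl 2-(5-hexadecylfuran-2-yl)acetate
Conditions: 8 (1 equiv), 10 (3 equiv), NiCl2·6H2O (20 mol%), 2,6-bis(pyrazol-1-yl)pyridine (20 mol%), AgNO3 (30 mol%), NMP, undivided cell, (+)Mg/(−)RVC, constant current, rt; dilute HCl work-up
Reagents that add atoms: none
Why: At the silver-coated cathode the Ni(II)–tridentate ligand complex is reduced to low-valent nickel, which transfers single electrons to both N-acyloxyphthalimides; each fragments with loss of CO2 and phthalimide anion to a primary alkyl radical, the radicals are captured at nickel, and a dialkylnickel(III) species reductively eliminates the CH2–CH2 bond while the sacrificial magnesium anode supplies the electrons. The closest known reaction type is the nickel-electrocatalytic doubly decarboxylative C(sp3)–C(sp3) cross-coupling of two primary redox-active esters, a reductive counterpart of the mixed Kolbe electrolysis. No ring is closed and no stereocentre is created. The step needs cross- over homo-coupling, which is addressed by the threefold excess of the inexpensive ester 10 and by the polarity spread of the three possible coupling products (hydrocarbon, monoester, diester), which should allow simple chromatographic separation. Chemoselectivity rests on the substrate: all redox events are cathodic, so the oxidation-labile furan never sees an anodic potential; the methyl ester is not reduced at the potential of the phthalimide ester; and the nucleophilic primary radicals are polarity-mismatched toward the electron-rich furan, whose three-methylene spacer should make ring attack slow relative to capture by nickel.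

**Compound list**
1 | furfural (furan-2-carbaldehyde) | O=Cc1ccco1 | starting material
2 | (3-carboxypropyl)triphenylphosphonium bromide | OC(=O)CCC[P+](c1ccccc1)(c1ccccc1)c1ccccc1.[Br-] | starting material
3 | sodium 4-(triphenylphosphoranylidene)butanoate | [Na+].[O-]C(=O)CCC=P(c1ccccc1)(c1ccccc1)c1ccccc1 | intermediate (not isolated)
4 | (Z)-5-(furan-2-yl)pent-4-enoic acid (carried on as the E/Z mixture) | OC(=O)CC/C=C\c1ccco1 | intermediate
5 | 5-(furan-2-yl)pentanoic acid | OC(=O)CCCCc1ccco1 | intermediate
6 | methyl iodoacetate | COC(=O)CI | starting material
7 | 5-[5-(2-methoxy-2-oxoethyl)furan-2-yl]pentanoic acid | COC(=O)Cc1ccc(CCCCC(=O)O)o1 | intermediate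
8 | 1,3-dioxoisoindolin-2-yl 5-[5-(2-methoxy-2-oxoethyl)furan-2-yl]pentanoate | COC(=O)Cc1ccc(CCCCC(=O)ON2C(=O)c3ccccc3C2=O)o1 | intermediate
9 | tridecanoic acid | CCCCCCCCCCCCC(=O)O | starting material
10 | 1,3-dioxoisoindolin-2-yl tridecanoate | CCCCCCCCCCCCC(=O)ON1C(=O)c2ccccc2C1=O | intermediate
11 | methyl 2-(5-hexadecylfuran-2-yl)acetate | CCCCCCCCCCCCCCCCc1ccc(CC(=O)OC)o1 | target

**Step count**
Total: 6 steps. Longest linear sequence: 5 steps (steps 1, 2, 3, 4, 6); step 5 is the one-step side branch.

**Steps most likely to fail, with fallbacks**

Step 6 (key step). The risks are statistical homo-coupling of either redox-active ester, loss of the radicals by hydrogen-atom capture or disproportionation, and cyclisation of the furylbutyl radical onto the ring before nickel capture. Fallback: a non-electrochemical, nickel-catalysed decarboxylative Negishi-type alkyl–alkyl coupling that sets out from 8 and comes back at 11. Ester 8 would be treated with didodecylzinc F1 (made in the flask from commercial dodecylmagnesium bromide and 0.5 equiv ZnCl2 in THF) in the presence of NiCl2·glyme (20 mol%) and 4,4′-di-tert-butyl-2,2′-bipyridine (40 mol%) in THF/DMF at rt. Only one radical is generated, so the cross-selectivity problem disappears; the methyl ester should tolerate the organozinc reagent. This fallback does not need 10.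

Step 3. The risks are incomplete conversion when the furan is the limiting component and oxidative degradation (ring opening) of the electron-rich furan by oxygen-centred radicals. Fallback: a polar two-step sequence that sets out from 5 and comes back at 7. Friedel–Crafts alkylation of 5 at the free α-position with racemic methyl 2-chloro-2-(methylsulfanyl)acetate F2 (prepared from commercial methyl (methylsulfanyl)acetate and N-chlorosuccinimide), using SnCl4 in CH2Cl2 at −20 to 0 °C, should give racemic 5-{5-[2-methoxy-1-(methylsulfanyl)-2-oxoethyl]furan-2-yl}pentanoic acid F3. Reductive desulfurisation with zinc dust in acetic acid would then deliver 7.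

Step 2. The risk is over-reduction, i.e. hydrogen uptake continuing into the furan ring or hydrogenolytic opening of the ring. Fallback: diimide reduction, setting out from 4 and coming back at 5, with diimide generated in situ from 2-nitrobenzenesulfonyl hydrazide and Et3N in CH2Cl2 at rt. Diimide saturates the C=C bond by concerted syn hydrogen transfer and cannot reduce the aromatic furan; this fallback makes no new compound (F0).

**Further compounds**
F1 | step 6 | didodecylzinc | CCCCCCCCCCCC[Zn]CCCCCCCCCCCC
F2 | step 3 | methyl 2-chloro-2-(methylsulfanyl)acetate (racemic) | COC(=O)C(Cl)SC
F3 | step 3 | 5-{5-[2-methoxy-1-(methylsulfanyl)-2-oxoethyl]furan-2-yl}pentanoic acid (racemic) | COC(=O)C(SC)c1ccc(CCCCC(=O)O)o1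
F0 | step 2 | none | none
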